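The route builds C2 (with its two methyl groups) and ether oxygen O1 of each dihydropyran ring (chroman numbering) from one molecule of acetone. The acetone is joined to an arene whose C8a carries fluoride ortho to a temporary C4 ketone. One tandem aldol addition/intramolecular SNAr on 2',4',6'-trifluoroacetophenone forges C3–C2 and O1–C8a and closes the pyran ring. The two remaining fluorides, activated by the same ketone, become the phenol oxygens. Deoxygenation at C4, C8 bromination and divergent acylation give the acyl chromans of both halves, which are joined at the bridging methine by catalyst-controlled addition to an ortho-quinone methide.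

Key step: step 1

Remark: half A is the chroman bearing the (2R)-2-methylbutanoyl group and half B the chroman bearing the isobutyryl group; by CIP analysis both stereocenters of the target are (R).
Remark: (2R)-2-methylbutanoic acid and 6-methylheptanal are taken as purchasable.
Remark: whether the quinidine- or the quinine-derived squaramide delivers the (R)-bridge cannot be predicted with confidence and is to be settled in the first run; in either case the catalyst is the N-[3,5-bis(trifluoromethyl)phenyl]squaramide of the 9-amino-9-deoxy-9-epi alkaloid.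

Step 1
Reactants: 1 2',4',6'-trifluoroacetophenone; 2 acetone
Product: 5 5,7-difluoro-2,2-dimethylchroman-4-one, via lithium enolate 3 (not isolated), via lithium aldolate 4 (not isolated)
Conditions: LiN(SiMe3)2 (1.05 equiv), THF, −78 °C; acetone (3 equiv), −78 °C; then DMPU, −78 °C to rt
Reagents that add atoms: none
Why: LiN(SiMe3)2 converts 1 into lithium enolate 3, whose methylene carbon adds to the carbonyl carbon of acetone (crossed aldol addition, C3–C2) to give tertiary lithium alkoxide 4; on warming with DMPU this alkoxide attacks the fluorine-bearing ring carbon ortho to the ketone and expels fluoride through a Meisenheimer adduct (intramolecular SNAr, O1–C8a). The closest known reaction types are the lithium-enolate aldol addition to ketones and the alkoxide SNAr cyclisation of 2-fluoroaryl ketones to chroman-4-ones, here run in tandem. The one ring that closes is the pyranone ring, formed by 6-exo attack of the alkoxide oxygen on the aromatic carbon (addition–elimination). No stereocenter is created. The step needs ring closure to outrun retro-aldol cleavage and dehydration of 4 and needs ortho over para fluoride displacement: the ketone stabilises the Meisenheimer adduct, the two ortho fluorides are equivalent by the mirror symmetry of the 2,4,6-trifluorophenyl ring, the para fluoride cannot be reached by the tether, and fluoride loss is irreversible so the reversible aldol equilibrium should drain into 5.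

Step 2
Reactants: 5 5,7-difluoro-2,2-dimethylchroman-4-one
Product: 7 5,7-bis(benzyloxy)-2,2-dimethylchroman-4-one, via monobenzyloxy fluoro chromanone 6 (not isolated)
Conditions: BnOH (2.5 equiv), NaH (2.5 equiv), DMF, 0 °C to 50 °C
Reagents that add atoms: benzyl alcohol, OCc1ccccc1
Why: Nucleophilic aromatic substitution (SNAr): C7–F is para and C5–F ortho to the C4 ketone, so sodium benzyloxide should displace both fluorides (the 7-substituted intermediate 6 expected first), installing both phenol oxygens in protected form before any base-sensitive stereocenter exists.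

Step 3
Reactants: 7 5,7-bis(benzyloxy)-2,2-dimethylchroman-4-one
Product: 9 5,7-bis(benzyloxy)-2,2-dimethylchroman, via chroman-4-ol aluminate 8 (not isolated)
Conditions: LiAlH4, AlCl3 (1:1), Et2O, 0 °C to rt
Reagents that add atoms: none
Why: Mixed-hydride hydrogenolysis of an alkoxy-substituted aryl ketone: hydride reduction to the benzylic aluminium alkoxide 8, ionisation to a cation stabilised by the three ring oxygens and a second hydride delivery should give the C4 methylene, while benzyl and alkyl aryl ethers tolerate the reagent.

Step 4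
Reactants: 9 5,7-bis(benzyloxy)-2,2-dimethylchroman
Product: 10 5,7-bis(benzyloxy)-8-bromo-2,2-dimethylchroman
Conditions: NBS (1.0 equiv), CH2Cl2, −78 °C to 0 °C, dark
Reagents that add atoms: N-bromosuccinimide, O=C1CCC(=O)N1Br
Why: Electrophilic aromatic bromination: both free positions are activated by three oxygens, but C8 (para to the C5 ether, next to the tied-back ring oxygen) is far less shielded than C6 between two benzyloxy groups, the site preference known for 5,7-di-O-benzyl flavans.

Step 5
Reactants: 10 5,7-bis(benzyloxy)-8-bromo-2,2-dimethylchroman; 11 N-methoxy-N-methylisobutyramide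
Product: 14 1-[5,7-bis(benzyloxy)-2,2-dimethylchroman-8-yl]-2-methylpropan-1-one, via aryllithium 12 (not isolated), via tetrahedral adduct 13 (not isolated)
Conditions: n-BuLi (1.05 equiv), THF, −78 °C; then 11, −78 °C to 0 °C; aq NH4Cl
Reagents that add atoms: none
Why: Bromine–lithium exchange gives aryllithium 12, which adds to the achiral Weinreb amide to form the chelated adduct 13 that persists until aqueous quench (Weinreb ketone synthesis), so the isobutyryl group should arrive at C8 only and without over-addition.

Step 6
Reactants: 14 1-[5,7-bis(benzyloxy)-2,2-dimethylchroman-8-yl]-2-methylpropan-1-one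
Product: 15 1-(5,7-dihydroxy-2,2-dimethylchroman-8-yl)-2-methylpropan-1-one
Conditions: H2 (1 atm), Pd/C (10 wt % Pd), EtOAc–MeOH, rt
Reagents that add atoms: none
Why: Catalytic hydrogenolysis of benzyl aryl ethers; the hindered aryl ketone flanked by two ortho oxygens should not be reduced under these conditions.

Step 7
Reactants: 15 1-(5,7-dihydroxy-2,2-dimethylchroman-8-yl)-2-methylpropan-1-one; 16 6-methylheptanal
Product: 19 1-{5,7-dihydroxy-2,2-dimethyl-6-[6-methyl-1-(4-methylbenzenesulfonyl)heptyl]chroman-8-yl}-2-methylpropan-1-one (racemic at the sulfonyl-bearing carbon), via carbinol 17 (not isolated), via benzylic cation 18 (not isolated)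
Conditions: 16 (1.5 equiv), TolSO2Na (3 equiv), HCO2H–H2O–CH2Cl2, rt
Reagents that add atoms: sodium p-toluenesulfinate, Cc1ccc(cc1)S(=O)[O-].[Na+]
Why: Acid-mediated three-component sulfonylalkylation of a phenol (Friedel–Crafts hydroxyalkylation followed by SN1 substitution): C6, the only free ring position of 15, adds to the protonated aldehyde, carbinol 17 ionises in formic acid to the benzylic cation 18 stabilised by the three ring oxygens (the O-protonated form of the quinone methide, which is not present as the neutral species in this acidic medium), and excess p-toluenesulfinic acid captures it at sulfur as the bench-stable sulfone 19, whose new benzylic center is racemic and is erased in step 11.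

Step 8
Reactants: 20 (2R)-2-methylbutanoic acid
Product: 22 (2R)-N-methoxy-N,2-dimethylbutanamide, via acyl imidazole 21 (not isolated)
Conditions: CDI, CH2Cl2, 0 °C to rt; then MeNHOMe·HCl, rt
Reagents that add atoms: N,O-dimethylhydroxylamine hydrochloride, CNOC.Cl
Why: Amide formation through acyl imidazole 21 (CDI activation); a simple α-branched acid without an N-acyl group should be activated and aminolysed without loss of the (R) configuration, which comes from the purchased acid.

Step 9
Reactants: 10 5,7-bis(benzyloxy)-8-bromo-2,2-dimethylchroman; 22 (2R)-N-methoxy-N,2-dimethylbutanamide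
Product: 25 (2R)-1-[5,7-bis(benzyloxy)-2,2-dimethylchroman-8-yl]-2-methylbutan-1-one, via arylmagnesium bromide 23 (not isolated), via magnesium adduct 24 (not isolated)
Conditions: Mg turnings (I2-activated, 1.5 equiv), LiCl (1.2 equiv), THF, rt to 40 °C; then 22, 0 °C to rt; aq NH4Cl
Reagents that add atoms: none
Why: Direct magnesium insertion into the C8–Br bond (Grignard formation, as for other 2,4,6-trialkoxyaryl bromides) gives arylmagnesium bromide 23, which is far less basic than the aryllithium used for the achiral amide in step 5 and should therefore add to the Weinreb amide without deprotonating its α-carbon; the chelated magnesium adduct 24 masks the ketone until quench (Weinreb ketone synthesis), so the (2R) center is carried over unchanged and no later step is strongly basic.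

Step 10
Reactants: 25 (2R)-1-[5,7-bis(benzyloxy)-2,2-dimethylchroman-8-yl]-2-methylbutan-1-one
Product: 26 (2R)-1-(5,7-dihydroxy-2,2-dimethylchroman-8-yl)-2-methylbutan-1-one
Conditions: H2 (1 atm), Pd/C (10 wt % Pd), EtOAc–MeOH, rt
Reagents that add atoms: none
Why: Neutral catalytic hydrogenolysis of the benzyl ethers, which should leave the hindered ketone and its α-stereocenter untouched.

Step 11
Reactants: 19 sulfone of half B; 26 (2R)-1-(5,7-dihydroxy-2,2-dimethylchroman-8-yl)-2-methylbutan-1-one
Product: 28 (2R)-1-{6-[(1R)-1-[5,7-dihydroxy-2,2-dimethyl-8-(2-methylpropanoyl)chroman-6-yl]-6-methylheptyl]-5,7-dihydroxy-2,2-dimethylchroman-8-yl}-2-methylbutan-1-one, via ortho-quinone methide 27 (not isolated)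
Conditions: quinidine- or quinine-derived squaramide (10 mol %, the pseudoenantiomer that delivers the (R)-bridge), aq NaHCO3, CH2Cl2, 0 °C
Reagents that add atoms: none
Why: Base-triggered 1,4-elimination of p-toluenesulfinate from the phenoxide of 19 releases the neutral ortho-quinone methide 27, and the squaramide–quinuclidine catalyst, hydrogen-bonded to the quinone methide carbonyl and to the phenoxide of 26, should direct conjugate addition of C6 of 26 (its only free ring position) to one face of the exocyclic carbon (catalytic asymmetric Friedel–Crafts-type Michael addition to an ortho-quinone methide made in situ from a 2-(1-sulfonylalkyl)phenol), so the bridging stereocenter is set under catalyst control while the (2R)-acyl center is not touched.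

**Compound list**

1 | 2',4',6'-trifluoroacetophenone | CC(=O)c1c(F)cc(F)cc1F | starting material
2 | acetone | CC(C)=O | starting material
3 | lithium 1-(2,4,6-trifluorophenyl)ethen-1-olate (formed in situ) | [Li+].[O-]C(=C)c1c(F)cc(F)cc1F | intermediate
4 | lithium 2-methyl-4-oxo-4-(2,4,6-trifluorophenyl)butan-2-olate (formed in situ) | [Li+].[O-]C(C)(C)CC(=O)c1c(F)cc(F)cc1F | intermediate
5 | 5,7-difluoro-2,2-dimethylchroman-4-one | CC1(C)CC(=O)c2c(F)cc(F)cc2O1 | intermediate
6 | 7-(benzyloxy)-5-fluoro-2,2-dimethylchroman-4-one (formed in situ) | CC1(C)CC(=O)c2c(F)cc(OCc3ccccc3)cc2O1 | intermediate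
7 | 5,7-bis(benzyloxy)-2,2-dimethylchroman-4-one | CC1(C)CC(=O)c2c(OCc3ccccc3)cc(OCc4ccccc4)cc2O1 | intermediate
8 | 5,7-bis(benzyloxy)-2,2-dimethylchroman-4-ol, racemic, present as its aluminium alkoxide (formed in situ) | CC1(C)CC(O)c2c(OCc3ccccc3)cc(OCc4ccccc4)cc2O1 | intermediate
9 | 5,7-bis(benzyloxy)-2,2-dimethylchroman | CC1(C)CCc2c(OCc3ccccc3)cc(OCc4ccccc4)cc2O1 | intermediate
10 | 5,7-bis(benzyloxy)-8-bromo-2,2-dimethylchroman | CC1(C)CCc2c(OCc3ccccc3)cc(OCc4ccccc4)c(Br)c2O1 | intermediate
11 | N-methoxy-N-methylisobutyramide | CC(C)C(=O)N(C)OC | starting material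
12 | [5,7-bis(benzyloxy)-2,2-dimethylchroman-8-yl]lithium (formed in situ) | [Li]c1c(OCc3ccccc3)cc(OCc4ccccc4)c2c1OC(C)(C)CC2 | intermediate
13 | lithium 1-[5,7-bis(benzyloxy)-2,2-dimethylchroman-8-yl]-1-[methoxy(methyl)amino]-2-methylpropan-1-olate (formed in situ) | CC(C)C([O-])(N(C)OC)c1c(OCc3ccccc3)cc(OCc4ccccc4)c2c1OC(C)(C)CC2.[Li+] | intermediate
14 | 1-[5,7-bis(benzyloxy)-2,2-dimethylchroman-8-yl]-2-methylpropan-1-one | CC(C)C(=O)c1c(OCc3ccccc3)cc(OCc4ccccc4)c2c1OC(C)(C)CC2 | intermediate
15 | 1-(5,7-dihydroxy-2,2-dimethylchroman-8-yl)-2-methylpropan-1-one | CC(C)C(=O)c1c(O)cc(O)c2c1OC(C)(C)CC2 | intermediate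
16 | 6-methylheptanal | CC(C)CCCCC=O | starting material
17 | 1-[5,7-dihydroxy-6-(1-hydroxy-6-methylheptyl)-2,2-dimethylchroman-8-yl]-2-methylpropan-1-one, racemic (formed in situ) | CC(C)C(=O)c1c(O)c(C(O)CCCCC(C)C)c(O)c2c1OC(C)(C)CC2 | intermediate
18 | 1-[5,7-dihydroxy-2,2-dimethyl-8-(2-methylpropanoyl)chroman-6-yl]-6-methylheptan-1-ylium formate, the benzylic cation of half B (O-protonated form of the quinone methide; formed in situ) | CC(C)C(=O)c1c(O)c([CH+]CCCCC(C)C)c(O)c2c1OC(C)(C)CC2.[O-]C=O | intermediate
19 | 1-{5,7-dihydroxy-2,2-dimethyl-6-[6-methyl-1-(4-methylbenzenesulfonyl)heptyl]chroman-8-yl}-2-methylpropan-1-one, racemic | CC(C)C(=O)c1c(O)c(C(CCCCC(C)C)S(=O)(=O)c3ccc(C)cc3)c(O)c2c1OC(C)(C)CC2 | intermediate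
20 | (2R)-2-methylbutanoic acid | CC[C@@H](C)C(=O)O | starting material
21 | 1-[(2R)-2-methylbutanoyl]-1H-imidazole (formed in situ) | CC[C@@H](C)C(=O)n1ccnc1 | intermediate
22 | (2R)-N-methoxy-N,2-dimethylbutanamide | CC[C@@H](C)C(=O)N(C)OC | intermediate
23 | [5,7-bis(benzyloxy)-2,2-dimethylchroman-8-yl]magnesium bromide (formed in situ) | Br[Mg]c1c(OCc3ccccc3)cc(OCc4ccccc4)c2c1OC(C)(C)CC2 | intermediate
24 | bromomagnesium (2R)-1-[5,7-bis(benzyloxy)-2,2-dimethylchroman-8-yl]-1-[methoxy(methyl)amino]-2-methylbutan-1-olate, mixture at the carbinolamine carbon (formed in situ) | CC[C@@H](C)C(O[Mg]Br)(N(C)OC)c1c(OCc3ccccc3)cc(OCc4ccccc4)c2c1OC(C)(C)CC2 | intermediate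
25 | (2R)-1-[5,7-bis(benzyloxy)-2,2-dimethylchroman-8-yl]-2-methylbutan-1-one | CC[C@@H](C)C(=O)c1c(OCc3ccccc3)cc(OCc4ccccc4)c2c1OC(C)(C)CC2 | intermediate
26 | (2R)-1-(5,7-dihydroxy-2,2-dimethylchroman-8-yl)-2-methylbutan-1-one | CC[C@@H](C)C(=O)c1c(O)cc(O)c2c1OC(C)(C)CC2 | intermediate
27 | ortho-quinone methide of half B: 7-hydroxy-2,2-dimethyl-6-(6-methylheptylidene)-8-(2-methylpropanoyl)-3,4-dihydro-2H-chromen-5(6H)-one, alkene geometry undefined (formed in situ) | CC(C)C(=O)C1=C(O)C(=CCCCCC(C)C)C(=O)C2=C1OC(C)(C)CC2 | intermediate
28 | (2R)-1-{6-[(1R)-1-[5,7-dihydroxy-2,2-dimethyl-8-(2-methylpropanoyl)chroman-6-yl]-6-methylheptyl]-5,7-dihydroxy-2,2-dimethylchroman-8-yl}-2-methylbutan-1-one | CC[C@@H](C)C(=O)c1c(O)c([C@H](CCCCC(C)C)c2c(O)c3c(c(C(=O)C(C)C)c2O)OC(C)(C)CC3)c(O)c2c1OC(C)(C)CC2 | target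

**Step count and risks**

Total steps: 11. Longest linear sequence: 8 steps (steps 1, 2, 3, 4, 5, 6, 7, 11).

Steps most likely to fail:

1. Step 11. The facial selectivity of the addition may be poor, because the quinone methide can exist as two alkene geometries and the uncatalysed phenoxide addition competes; base-induced retro-addition of the product could also scramble the bridge. Fallback: setting out from 19 and 26, the coupling would be run with NaHCO3 alone (CH2Cl2–H2O, 0 °C) without a chiral catalyst. This should give 28 together with its bridge epimer (2R)-1-{6-[(1S)-1-[5,7-dihydroxy-2,2-dimethyl-8-(2-methylpropanoyl)chroman-6-yl]-6-methylheptyl]-5,7-dihydroxy-2,2-dimethylchroman-8-yl}-2-methylbutan-1-one F1. Because of the fixed (2R)-acyl center the two are diastereomers, so stereocontrol would be replaced by preparative HPLC separation (chiral stationary phase if required); the fallback returns to the route at 28.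

2. Step 7. The benzylic cation 18 may be intercepted by unreacted 15 faster than by sulfinate, giving the symmetric bis-chroman, or may lose a proton to the vinyl phenol. Fallback: setting out from 15 and 16, a Mannich (Betti-type) three-component reaction with morpholine (EtOH, rt) proceeds through the preformed iminium ion and not through a benzylic cation. It should give the aminoalkyl phenol 1-{5,7-dihydroxy-2,2-dimethyl-6-[6-methyl-1-(morpholin-4-yl)heptyl]chroman-8-yl}-2-methylpropan-1-one F2. F2 would replace 19: with 26 and the chiral phosphoric acid (R)-3,3'-bis(2,4,6-triisopropylphenyl)-1,1'-binaphthyl-2,2'-diyl hydrogen phosphate (toluene, rt), protonation of the amine releases 27 inside a chiral ion pair and the addition returns to the route at 28.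

3. Step 1. Retro-aldol cleavage or dehydration of aldolate 4 may outrun ring closure, or an alkoxide may displace the para fluoride intermolecularly. Fallback: setting out from 1, silylation (Me3SiOTf, Et3N, CH2Cl2, 0 °C) should give the silyl enol ether trimethyl{[1-(2,4,6-trifluorophenyl)ethenyl]oxy}silane F3. A Mukaiyama aldol addition to acetone (TiCl4, CH2Cl2, −78 °C) would then give, under non-basic conditions, the isolable 3-hydroxy-3-methyl-1-(2,4,6-trifluorophenyl)butan-1-one F4. Ring closure of F4 by intramolecular SNAr (K2CO3, DMF, rt to 50 °C) returns to the route at 5, at the price of making the two bonds in two separate operations.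

**Further compounds**

F1 | step 11 | (2R)-1-{6-[(1S)-1-[5,7-dihydroxy-2,2-dimethyl-8-(2-methylpropanoyl)chroman-6-yl]-6-methylheptyl]-5,7-dihydroxy-2,2-dimethylchroman-8-yl}-2-methylbutan-1-one | CC[C@@H](C)C(=O)c1c(O)c([C@@H](CCCCC(C)C)c2c(O)c3c(c(C(=O)C(C)C)c2O)OC(C)(C)CC3)c(O)c2c1OC(C)(C)CC2
F2 | step 7 | 1-{5,7-dihydroxy-2,2-dimethyl-6-[6-methyl-1-(morpholin-4-yl)heptyl]chroman-8-yl}-2-methylpropan-1-one, racemic | CC(C)C(=O)c1c(O)c(C(CCCCC(C)C)N3CCOCC3)c(O)c2c1OC(C)(C)CC2
F3 | step 1 | trimethyl{[1-(2,4,6-trifluorophenyl)ethenyl]oxy}silane | C=C(O[Si](C)(C)C)c1c(F)cc(F)cc1F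
F4 | step 1 | 3-hydroxy-3-methyl-1-(2,4,6-trifluorophenyl)butan-1-one | CC(C)(O)CC(=O)c1c(F)cc(F)cc1F
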